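## Retrosynthetic overview

1. Target 32 comes from the bicyclic dienyl ether 29 (rings A and B) by late adjustment only: oxidation at C6, chlorination at C5 with N-chlorosuccinimide, and acetonide hydrolysis.
2. 29 comes from the acyclic dienyne 28 by one tandem ring-closing dienyne metathesis. Ring A (carbocycle C4a–C5–C6–C7–C8–C8a) closes first through C4a=C5, then ring B (pyran O2–C3–C4–C4a–C8a–C1) closes through C3=C4. The enabling feature is the heteroannular diene C3=C4–C4a=C5 spanning both rings: its inner atoms C4/C4a are a terminal alkyne on C8a, and its outer atoms C3/C5 are alkene termini (enol ether and vinyl carbinol).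
3. 28 comes from ester 26 by Tebbe methylenation and desilylation; 26 is made by esterifying diol 24 with dienoic acid 11 (fragment 2: Fráter–Seebach methylation, Wittig, Horner–Wadsworth–Emmons).
4. 24 comes from reductive opening and vinylation of δ-lactone acetonide 21. The lactone is a temporary ring in which the single C8a stereocentre directs syn-dihydroxylation to set C7 and C8. It is built from (S)-2-vinyloxirane and a silylacetylene by epoxide opening, methacrylation and ring-closing metathesis.

Key step: step 18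

Remark: atoms of all intermediates carry the locants of the target (core C1, O2, C3, C4, C4a, C5–C8, C8a; side chain C1′–C7′).
Assumption: (S)-2-vinyloxirane (13) is taken as a commercial, enantiopure epoxide.

## Route

Step 1
Reactants: 1 ethyl (S)-3-hydroxybutanoate
Product: 3 ethyl (2S,3S)-3-hydroxy-2-methylbutanoate, via dilithium alkoxide enolate 2 (not isolated)
Conditions: LiN(iPr)2 (2.2 equiv), THF, −50 to −20 °C; then MeI, DMPU, −78 to 0 °C
Reagents that add atoms: iodomethane CI
Why: Fráter–Seebach alkylation, in which the chelated dianion 2 is methylated on the face away from the C3 methyl group of the six-membered lithium chelate, so the anti (2S,3S) ester should form and C5′ is set from the purchased C6′ stereocentre.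

Step 2
Reactants: 3 ethyl (2S,3S)-3-hydroxy-2-methylbutanoate
Product: 4 ethyl (2S,3S)-3-[(tert-butyldimethylsilyl)oxy]-2-methylbutanoate
Conditions: TBSCl, imidazole, DMF, rt
Reagents that add atoms: tert-butyldimethylsilyl chloride CC(C)(C)[Si](C)(C)Cl
Why: Standard silylation of a secondary alcohol, needed to carry the C6′ hydroxyl through base, hydride and titanium chemistry.

Step 3
Reactants: 4 ethyl (2S,3S)-3-[(tert-butyldimethylsilyl)oxy]-2-methylbutanoate
Product: 5 (2S,3S)-3-[(tert-butyldimethylsilyl)oxy]-2-methylbutanal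
Conditions: iBu2AlH (1.05 equiv), CH2Cl2, −78 °C
Reagents that add atoms: none
Why: Partial ester reduction stops at the aluminium hemiacetal at low temperature and should release the aldehyde on work-up without epimerising the α-stereocentre.

Step 4
Reactants: 5 (2S,3S)-3-[(tert-butyldimethylsilyl)oxy]-2-methylbutanal; 6 2-(triphenyl-λ5-phosphanylidene)propanal
Product: 7 (2E,4R,5S)-5-[(tert-butyldimethylsilyl)oxy]-2,4-dimethylhex-2-enal
Conditions: toluene, 90 °C
Reagents that add atoms: none
Why: Wittig olefination with a stabilised, α-branched ylide should give the (E)-trisubstituted enal (the C3′=C4′ alkene of the target).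

Step 5
Reactants: 7 (2E,4R,5S)-5-[(tert-butyldimethylsilyl)oxy]-2,4-dimethylhex-2-enal; 8 triethyl phosphonoacetate
Product: 10 ethyl (2E,4E,6R,7S)-7-[(tert-butyldimethylsilyl)oxy]-4,6-dimethylocta-2,4-dienoate, via sodium phosphonoacetate anion 9 (not isolated)
Conditions: NaH, THF, 0 °C to rt
Reagents that add atoms: none
Why: Horner–Wadsworth–Emmons olefination of an enal with a stabilised phosphonate anion should give the (E)-configured C1′=C2′ alkene.

Step 6
Reactants: 10 ethyl (2E,4E,6R,7S)-7-[(tert-butyldimethylsilyl)oxy]-4,6-dimethylocta-2,4-dienoate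
Product: 11 (2E,4E,6R,7S)-7-[(tert-butyldimethylsilyl)oxy]-4,6-dimethylocta-2,4-dienoic acid
Conditions: LiOH, THF/MeOH/H2O, rt; then cold dilute HCl to pH 4
Reagents that add atoms: lithium hydroxide [Li+].[OH-]
Why: Saponification of the ethyl ester, which the secondary silyl ether and the diene should tolerate.

Step 7
Reactants: 12 ethynyl(triisopropyl)silane; 13 (S)-2-vinyloxirane
Product: 16 (S)-2-[(triisopropylsilyl)ethynyl]but-3-en-1-ol, via lithium (triisopropylsilyl)acetylide 14 (not isolated), via diethyl[(triisopropylsilyl)ethynyl]alane 15 (not isolated)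
Conditions: nBuLi, toluene, 0 °C; Et2AlCl, 0 °C; then 13, 0 °C to rt
Reagents that add atoms: none
Why: Alkynylalane opening of a vinyl epoxide, in which the Lewis-acidic aluminium activates the oxirane and the alkynyl group should be delivered to the allylic carbon with inversion (SN2), which sets C8a.

Step 8
Reactants: 16 (S)-2-[(triisopropylsilyl)ethynyl]but-3-en-1-ol; 17 methacryloyl chloride
Product: 18 (S)-2-[(triisopropylsilyl)ethynyl]but-3-en-1-yl methacrylate
Conditions: Et3N, DMAP (cat.), CH2Cl2, 0 °C
Reagents that add atoms: none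
Why: Acylation of a primary alcohol under mild base, which should leave the doubly activated C8a–H untouched.

Step 9
Reactants: 18 (S)-2-[(triisopropylsilyl)ethynyl]but-3-en-1-yl methacrylate
Product: 19 (S)-3-methyl-5-[(triisopropylsilyl)ethynyl]-5,6-dihydro-2H-pyran-2-one
Conditions: second-generation Grubbs catalyst (H2IMes)(PCy3)Cl2Ru=CHPh (5 mol %), toluene, 80 °C
Reagents that add atoms: none
Why: Ring-closing metathesis of the methacrylate of a homoallylic alcohol should close the α-methyl unsaturated δ-lactone, a temporary ring that holds the C7=C8 alkene in a six-membered ring next to C8a, while the hindered silylalkyne stays out of the metathesis.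

Step 10
Reactants: 19 (S)-3-methyl-5-[(triisopropylsilyl)ethynyl]-5,6-dihydro-2H-pyran-2-one
Product: 20 (3R,4R,5S)-3,4-dihydroxy-3-methyl-5-[(triisopropylsilyl)ethynyl]tetrahydro-2H-pyran-2-one
Conditions: OsO4 (5 mol %), N-methylmorpholine N-oxide, citric acid, acetone/H2O, rt
Reagents that add atoms: osmium tetroxide O=[Os](=O)(=O)=O; N-methylmorpholine N-oxide C[N+]1([O-])CCOCC1; water O
Why: Catalytic syn-dihydroxylation of the lactone alkene should occur on the face anti to the C5 silylalkynyl group, so C7 and C8 are set cis to each other and trans to the alkyne (substrate control from C8a).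

Step 11
Reactants: 20 (3R,4R,5S)-3,4-dihydroxy-3-methyl-5-[(triisopropylsilyl)ethynyl]tetrahydro-2H-pyran-2-one
Product: 21 (3aR,7S,7aR)-2,2,3a-trimethyl-7-[(triisopropylsilyl)ethynyl]tetrahydro-4H-[1,3]dioxolo[4,5-c]pyran-4-one
Conditions: 2,2-dimethoxypropane, camphorsulfonic acid (cat.), acetone, rt
Reagents that add atoms: 2,2-dimethoxypropane COC(C)(C)OC
Why: Acetonide formation on a cis-1,2-diol; the cis-fused dioxolane later keeps C6 and C8a on the same side for the ring A closure.

Step 12
Reactants: 21 (3aR,7S,7aR)-2,2,3a-trimethyl-7-[(triisopropylsilyl)ethynyl]tetrahydro-4H-[1,3]dioxolo[4,5-c]pyran-4-one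
Product: 22 (3aR,7S,7aR)-2,2,3a-trimethyl-7-[(triisopropylsilyl)ethynyl]tetrahydro-4H-[1,3]dioxolo[4,5-c]pyran-4-ol (anomeric mixture)
Conditions: iBu2AlH (1.1 equiv), CH2Cl2, −78 °C
Reagents that add atoms: none
Why: Partial reduction of a δ-lactone to the lactol, which cannot epimerise at C7 because that carbon is quaternary.

Step 13
Reactants: 22 lactol (anomeric mixture)
Product: 24 (R)-1-{(4S,5R)-5-[(S)-1-hydroxy-4-(triisopropylsilyl)but-3-yn-2-yl]-2,2,4-trimethyl-1,3-dioxolan-4-yl}prop-2-en-1-ol, via ring-opened aldehyde alkoxide 23 (not isolated)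
Conditions: CH2=CHMgBr (4 equiv), THF, −78 to 0 °C
Reagents that add atoms: vinylmagnesium bromide C=C[Mg]Br
Why: Grignard addition to the lactol through its open hydroxy-aldehyde form opens the temporary lactone ring for good; Cram-chelate control (aldehyde oxygen and C7 acetonide oxygen) should favour the (R)-carbinol drawn, and the C6 epimer would serve equally because C6 becomes a ketone in step 19.

Step 14
Reactants: 24 diol; 11 (2E,4E,6R,7S)-7-[(tert-butyldimethylsilyl)oxy]-4,6-dimethylocta-2,4-dienoic acid
Product: 25 (S)-2-{(4R,5S)-5-[(R)-1-hydroxyprop-2-en-1-yl]-2,2,5-trimethyl-1,3-dioxolan-4-yl}-4-(triisopropylsilyl)but-3-yn-1-yl (2E,4E,6R,7S)-7-[(tert-butyldimethylsilyl)oxy]-4,6-dimethylocta-2,4-dienoate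
Conditions: EDC hydrochloride, DMAP (cat.), CH2Cl2, 0 °C
Reagents that add atoms: none
Why: Steglich esterification, which should acylate only the primary C1 hydroxyl because the C6 carbinol is secondary and flanked by the quaternary C7; this joins both fragments and installs O2–C3.

Step 15
Reactants: 25 primary dienoate ester
Product: 26 C6 triethylsilyl ether of 25
Conditions: TESOTf, 2,6-lutidine, CH2Cl2, −78 to 0 °C
Reagents that add atoms: triethylsilyl trifluoromethanesulfonate CC[Si](CC)(CC)OS(=O)(=O)C(F)(F)F
Why: Silyl triflate protection of the hindered allylic alcohol so that no acidic OH meets the titanium methylidene in step 16.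

Step 16
Reactants: 26 C6 triethylsilyl ether
Product: 27 enol ether (ester C=O of 26 replaced by C=CH2; a 2-alkoxy-1,3,5-triene)
Conditions: Tebbe reagent Cp2Ti(μ-Cl)(μ-CH2)AlMe2 (1.5 equiv), pyridine (cat.), THF/toluene, −40 to 0 °C; aqueous NaOH work-up, Et3N-deactivated silica
Reagents that add atoms: Tebbe reagent C[Al-]1(C)C[Ti]([Cl+]1)(C1C=CC=C1)C1C=CC=C1
Why: Tebbe methylenation of an ester to a 1,1-disubstituted enol ether; the ester carbonyl should trap the titanium methylidene at low temperature faster than the alkyne, which is shielded by the triisopropylsilyl group and the branched C8a.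

Step 17
Reactants: 27 enol ether
Product: 28 dienyne (terminal alkyne on C8a, free C6 and C6′ hydroxyls, enol ether intact)
Conditions: Bu4NF (5 equiv), THF, 0 to 40 °C
Reagents that add atoms: none
Why: Fluoride cleaves the alkynyl C–Si bond and both O-silyl ethers in one operation, and the enol ether is stable to these basic conditions.

Step 18
Reactants: 28 dienyne
Product: 29 bicyclic dienyl ether: 7,8-O-isopropylidene acetal of (6R,7S,8R,8aS)-3-[(1E,3E,5R,6S)-6-hydroxy-3,5-dimethylhepta-1,3-dien-1-yl]-7-methyl-6,7,8,8a-tetrahydro-1H-isochromene-6,7,8-triol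
Conditions: second-generation Grubbs catalyst (H2IMes)(PCy3)Cl2Ru=CHPh (10 mol %), ethylene (1 atm), toluene (0.002 M), 70 °C
Reagents that add atoms: none
Why: The ruthenium alkylidene should load onto the monosubstituted C5 vinyl group (assisted by the free allylic C6 hydroxyl) and add across the C4a≡C4 alkyne to close ring A and leave a conjugated vinylalkylidene on C4, which then undergoes ring-closing metathesis with the enol ether C3=CH2 to close ring B by forming C3=C4 with loss of ethene. The closest known reaction type is the tandem ring-closing metathesis of dienynes to fused bicyclic 1,3-dienes, joined to the established ring-closing metathesis of ester-derived enol ethers. Ring A closes in the exo mode of enyne metathesis (six-membered, only C4a of the alkyne inside the ring) and ring B by ordinary alkylidene–alkene closure (six-membered). No stereocentre is formed: C7, C8 and C8a are carried over from 28, and the cis-fused acetonide keeps C6 and C8a gauche so that both chain ends reach the alkyne. The step needs chemoselective initiation and six-membered closures only: the vinyl carbinol is the only unhindered terminal alkene (the enol ether is 1,1-disubstituted, the side-chain alkenes are internal or trisubstituted), and the three-atom tethers from C8a make the endo alternatives seven- and five-membered. If ethylene adds to the alkyne first, the resulting 1,3-diene can only undergo the same two six-membered closures, so that pathway should converge on 29.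

Step 19
Reactants: 29 bicyclic dienyl ether
Product: 30 dienone: 7,8-O-isopropylidene acetal of the 5-deschloro target
Conditions: MnO2 (excess), CH2Cl2, rt (29 used crude)
Reagents that add atoms: none
Why: MnO2 should oxidise only the activated dienylic C6 alcohol and leave the saturated C6′ carbinol, giving the doubly vinylogous ester O2–C3=C4–C4a=C5–C6=O.

Step 20
Reactants: 30 dienone
Product: 31 7,8-O-isopropylidene acetal of the target
Conditions: N-chlorosuccinimide (1.05 equiv), MeCN, 0 °C to rt
Reagents that add atoms: N-chlorosuccinimide O=C1CCC(=O)N1Cl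
Why: Electrophilic chlorination at C5, the α-carbon of the doubly vinylogous ester and the most nucleophilic site of the push–pull system, as in the halogenation of azaphilone-type dienones.

Step 21
Reactants: 31 7,8-O-isopropylidene acetal of the target
Product: 32 (7R,8R,8aS)-5-chloro-7,8-dihydroxy-3-[(1E,3E,5R,6S)-6-hydroxy-3,5-dimethylhepta-1,3-dien-1-yl]-7-methyl-8,8a-dihydro-1H-isochromen-6(7H)-one
Conditions: AcOH/H2O (4:1), 40 °C
Reagents that add atoms: none
Why: Acid-catalysed acetonide hydrolysis, which the vinylogous-ester chromophore should tolerate, releases the cis-7,8-diol without touching any stereocentre.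

## Compound list

1 | ethyl (S)-3-hydroxybutanoate | CCOC(=O)C[C@H](C)O | starting material
2 | dilithium alkoxide enolate of 1 | CCO/C(O[Li])=C/[C@H](C)O[Li] | intermediate
3 | ethyl (2S,3S)-3-hydroxy-2-methylbutanoate | CCOC(=O)[C@@H](C)[C@H](C)O | intermediate
4 | ethyl (2S,3S)-3-[(tert-butyldimethylsilyl)oxy]-2-methylbutanoate | CCOC(=O)[C@@H](C)[C@H](C)O[Si](C)(C)C(C)(C)C | intermediate
5 | (2S,3S)-3-[(tert-butyldimethylsilyl)oxy]-2-methylbutanal | O=C[C@@H](C)[C@H](C)O[Si](C)(C)C(C)(C)C | intermediate
6 | 2-(triphenyl-λ5-phosphanylidene)propanal | CC(C=O)=P(c1ccccc1)(c1ccccc1)c1ccccc1 | starting material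
7 | (2E,4R,5S)-5-[(tert-butyldimethylsilyl)oxy]-2,4-dimethylhex-2-enal | O=C/C(C)=C/[C@@H](C)[C@H](C)O[Si](C)(C)C(C)(C)C | intermediate
8 | triethyl phosphonoacetate | CCOC(=O)CP(=O)(OCC)OCC | starting material
9 | sodium salt of 8 | CCOC(=O)[CH-]P(=O)(OCC)OCC.[Na+] | intermediate
10 | ethyl (2E,4E,6R,7S)-7-[(tert-butyldimethylsilyl)oxy]-4,6-dimethylocta-2,4-dienoate | CCOC(=O)/C=C/C(C)=C/[C@@H](C)[C@H](C)O[Si](C)(C)C(C)(C)C | intermediate
11 | (2E,4E,6R,7S)-7-[(tert-butyldimethylsilyl)oxy]-4,6-dimethylocta-2,4-dienoic acid | OC(=O)/C=C/C(C)=C/[C@@H](C)[C@H](C)O[Si](C)(C)C(C)(C)C | intermediate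
12 | ethynyl(triisopropyl)silane | C#C[Si](C(C)C)(C(C)C)C(C)C | starting material
13 | (S)-2-vinyloxirane | C=C[C@H]1CO1 | starting material
14 | lithium (triisopropylsilyl)acetylide | [Li]C#C[Si](C(C)C)(C(C)C)C(C)C | intermediate
15 | diethyl[(triisopropylsilyl)ethynyl]alane | CC[Al](CC)C#C[Si](C(C)C)(C(C)C)C(C)C | intermediate
16 | (S)-2-[(triisopropylsilyl)ethynyl]but-3-en-1-ol | OC[C@H](C#C[Si](C(C)C)(C(C)C)C(C)C)C=C | intermediate
17 | methacryloyl chloride | CC(=C)C(Cl)=O | starting material
18 | (S)-2-[(triisopropylsilyl)ethynyl]but-3-en-1-yl methacrylate | CC(=C)C(=O)OC[C@H](C#C[Si](C(C)C)(C(C)C)C(C)C)C=C | intermediate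
19 | (S)-3-methyl-5-[(triisopropylsilyl)ethynyl]-5,6-dihydro-2H-pyran-2-one | CC1=C[C@@H](C#C[Si](C(C)C)(C(C)C)C(C)C)COC1=O | intermediate
20 | (3R,4R,5S)-3,4-dihydroxy-3-methyl-5-[(triisopropylsilyl)ethynyl]tetrahydro-2H-pyran-2-one | O=C1OC[C@H](C#C[Si](C(C)C)(C(C)C)C(C)C)[C@@H](O)[C@@]1(C)O | intermediate
21 | (3aR,7S,7aR)-2,2,3a-trimethyl-7-[(triisopropylsilyl)ethynyl]tetrahydro-4H-[1,3]dioxolo[4,5-c]pyran-4-one | O=C1OC[C@H](C#C[Si](C(C)C)(C(C)C)C(C)C)[C@H]2OC(C)(C)O[C@@]12C | intermediate
22 | (3aR,7S,7aR)-2,2,3a-trimethyl-7-[(triisopropylsilyl)ethynyl]tetrahydro-4H-[1,3]dioxolo[4,5-c]pyran-4-ol (anomeric mixture) | OC1OC[C@H](C#C[Si](C(C)C)(C(C)C)C(C)C)[C@H]2OC(C)(C)O[C@@]12C | intermediate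
23 | ring-opened aldehyde of 22 as its bromomagnesium alkoxide | O=C[C@]1(C)OC(C)(C)O[C@@H]1[C@H](CO[Mg]Br)C#C[Si](C(C)C)(C(C)C)C(C)C | intermediate
24 | (R)-1-{(4S,5R)-5-[(S)-1-hydroxy-4-(triisopropylsilyl)but-3-yn-2-yl]-2,2,4-trimethyl-1,3-dioxolan-4-yl}prop-2-en-1-ol | C=C[C@@H](O)[C@]1(C)OC(C)(C)O[C@@H]1[C@H](CO)C#C[Si](C(C)C)(C(C)C)C(C)C | intermediate
25 | primary (C1–O) ester of 24 with acid 11, C6 hydroxyl free | C=C[C@@H](O)[C@]1(C)OC(C)(C)O[C@@H]1[C@H](COC(=O)/C=C/C(C)=C/[C@@H](C)[C@H](C)O[Si](C)(C)C(C)(C)C)C#C[Si](C(C)C)(C(C)C)C(C)C | intermediate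
26 | C6 triethylsilyl ether of 25 | C=C[C@@H](O[Si](CC)(CC)CC)[C@]1(C)OC(C)(C)O[C@@H]1[C@H](COC(=O)/C=C/C(C)=C/[C@@H](C)[C@H](C)O[Si](C)(C)C(C)(C)C)C#C[Si](C(C)C)(C(C)C)C(C)C | intermediate
27 | enol ether from 26 (ester C=O replaced by C=CH2) | C=C[C@@H](O[Si](CC)(CC)CC)[C@]1(C)OC(C)(C)O[C@@H]1[C@H](COC(=C)/C=C/C(C)=C/[C@@H](C)[C@H](C)O[Si](C)(C)C(C)(C)C)C#C[Si](C(C)C)(C(C)C)C(C)C | intermediate
28 | dienyne: fully desilylated 27 | C=C[C@@H](O)[C@]1(C)OC(C)(C)O[C@@H]1[C@H](COC(=C)/C=C/C(C)=C/[C@@H](C)[C@H](C)O)C#C | intermediate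
29 | bicyclic dienyl ether: 7,8-O-isopropylidene acetal of (6R,7S,8R,8aS)-3-[(1E,3E,5R,6S)-6-hydroxy-3,5-dimethylhepta-1,3-dien-1-yl]-7-methyl-6,7,8,8a-tetrahydro-1H-isochromene-6,7,8-triol | CC(/C=C/C1=CC2=C[C@@H](O)[C@]3(C)OC(C)(C)O[C@@H]3[C@@H]2CO1)=C\[C@@H](C)[C@H](C)O | intermediate
30 | 7,8-O-isopropylidene acetal of the 5-deschloro target | CC(/C=C/C1=CC2=CC(=O)[C@]3(C)OC(C)(C)O[C@@H]3[C@@H]2CO1)=C\[C@@H](C)[C@H](C)O | intermediate
31 | 7,8-O-isopropylidene acetal of the target | CC(/C=C/C1=CC2=C(Cl)C(=O)[C@]3(C)OC(C)(C)O[C@@H]3[C@@H]2CO1)=C\[C@@H](C)[C@H](C)O | intermediate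
32 | (7R,8R,8aS)-5-chloro-7,8-dihydroxy-3-[(1E,3E,5R,6S)-6-hydroxy-3,5-dimethylhepta-1,3-dien-1-yl]-7-methyl-8,8a-dihydro-1H-isochromen-6(7H)-one | CC(/C=C/C1=CC2=C(Cl)C(=O)[C@](C)(O)[C@H](O)[C@@H]2CO1)=C\[C@@H](C)[C@H](C)O | target

## Step count and risks

Total step count: 21. Longest linear sequence: 15 steps (steps 7 to 21); fragment 2 (steps 1 to 6) joins at step 14.

Steps most likely to fail:

1. Step 18. The vinylalkylidene formed after the first ring closure may fail to close onto the hindered 1,1-disubstituted enol ether and be lost instead to intermolecular metathesis or oligomerisation of the terminal alkyne. Fallback: the C3=C4 bond is made by carbonyl–olefin metathesis of the ester instead of enol-ether metathesis. It sets out from 26. AgF in MeCN/MeOH with brief acidic work-up removes only the alkynyl silyl group to give the terminal-alkyne ester F1. Second-generation Grubbs catalyst under ethylene closes ring A by exo enyne metathesis, an isomerisation, to give the C4a-vinyl triene ester F2. A Takai–Utimoto-type titanium ethylidene (TiCl4, Zn, PbCl2, TMEDA, CH3CHBr2, THF) then converts the C4 vinyl group and the ester carbonyl into the cyclic enol ether, the bis-silylated bicycle F3. Bu4NF removes both O-silyl groups and the route is rejoined at 29.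

2. Step 16. The titanium methylidene may add to the silylalkyne (titanacyclobutene formation) in competition with ester methylenation. Fallback: the alkyne is consumed before any titanium reagent is used. It sets out from 26 and passes through the terminal-alkyne ester F1 and the C4a-vinyl triene ester F2 as described above. Tebbe methylenation of F2, which no longer holds an alkyne, gives the enol ether triene F4. Ordinary ring-closing metathesis of the C4 vinyl group with the enol ether (second-generation Grubbs catalyst) gives the bis-silylated bicycle F3, and Bu4NF returns to the route at 29.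

3. Step 7. Regiocontrol in the epoxide opening may be lost, with attack at the terminal carbon or in the SN2′ sense instead of at the allylic carbon. Fallback: C8a is set by opening a 2,3-epoxy alcohol at its allylic C3 position. It sets out from silylacetylene 12, converted into alane 15 as in step 7. (E)-Penta-2,4-dien-1-ol is epoxidised by Sharpless asymmetric epoxidation (Ti(OiPr)4, L-(+)-diethyl tartrate, tBuOOH, CH2Cl2, −20 °C) to the (2S,3S)-epoxy alcohol F5. Alane 15 opens F5 at C3 with inversion to give the 1,2-diol F6. NaIO4 cleaves the diol to the configurationally labile aldehyde F7, which is reduced at once with NaBH4 to rejoin the route at 16.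

Further compounds
F1 | step 18 | terminal-alkyne ester (26 without the alkynyl silyl group) | C=C[C@@H](O[Si](CC)(CC)CC)[C@]1(C)OC(C)(C)O[C@@H]1[C@H](COC(=O)/C=C/C(C)=C/[C@@H](C)[C@H](C)O[Si](C)(C)C(C)(C)C)C#C
F2 | step 18 | ring A triene ester (C4a-vinyl, C4a=C5) | C=CC1=C[C@@H](O[Si](CC)(CC)CC)[C@]2(C)OC(C)(C)O[C@@H]2[C@@H]1COC(=O)/C=C/C(C)=C/[C@@H](C)[C@H](C)O[Si](C)(C)C(C)(C)C
F3 | step 18 | bis-silylated bicycle (29 with C6 triethylsilyl and C6′ tert-butyldimethylsilyl ethers) | CC(/C=C/C1=CC2=C[C@@H](O[Si](CC)(CC)CC)[C@]3(C)OC(C)(C)O[C@@H]3[C@@H]2CO1)=C\[C@@H](C)[C@H](C)O[Si](C)(C)C(C)(C)C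
F4 | step 16 | enol ether triene (F2 with ester C=O replaced by C=CH2) | C=CC1=C[C@@H](O[Si](CC)(CC)CC)[C@]2(C)OC(C)(C)O[C@@H]2[C@@H]1COC(=C)/C=C/C(C)=C/[C@@H](C)[C@H](C)O[Si](C)(C)C(C)(C)C
F5 | step 7 | [(2S,3S)-3-vinyloxiran-2-yl]methanol | OC[C@@H]1O[C@H]1C=C
F6 | step 7 | (2R,3S)-3-[(triisopropylsilyl)ethynyl]pent-4-ene-1,2-diol | OC[C@H](O)[C@H](C#C[Si](C(C)C)(C(C)C)C(C)C)C=C
F7 | step 7 | (S)-2-[(triisopropylsilyl)ethynyl]but-3-enal | O=C[C@H](C#C[Si](C(C)C)(C(C)C)C(C)C)C=C
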